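**Plan**

- Kaurane numbering is used. The ring atoms C5 to C14 of the ten-membered ring are the perimeter of two six-membered rings that share C8–C9. The target is therefore latent in a trans-fused podocarpa-8,11,13-triene (rings A and B plus a sacrificial anisole ring C) with the C5-H/C10-methyl pair already in place.
- Retrosynthetic cuts, in order: C16=C17 (Mannich methylenation); C8–C15 (benzoin closure, C8=C14 by dehydration); C8/C9 rejoined as the ring-fusion alkene (ozonolysis retron); C13=C16 (Wittig); C11–O (gamma-hydroxylation of the C7 enone); ring C back to the anisole (Birch); C9–C10 and C4–C5 (polyene bicyclisation); C6–C7 (Grignard coupling).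
- Forward: the chain is joined at C6–C7, rings A and B close together onto the arene, ring C is dearomatised, ozonolysis merges rings B and C into the ten-membered ring, and the cyclopentenone closes last.
- Stereochemistry: C5/C10 from the chiral acid and the chair-chair fold of the E alkene; C11 from peracid attack anti to the C10 methyl; C13 from hydrogenation directed by the C11 hydroxyl; C7 from axial hydride addition to the C7 enone.

Key step: step 2

Assumption: the (S)-binaphthol acid is taken to give the ent (5R,10R) series, the mirror image of the sense known for (R)-binaphthol-derived acids; if the sense is reversed, the (R)-ligand is used with no other change.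

Remark: in the tricyclic intermediates "syn" and "anti" refer to the face carrying the C10 methyl. Compounds 7–11 may be carried as C7 epimers and 11–14 as alkene isomers, since both converge (steps 7 and 9).

**Route**

Step 1
Reactants: 1 3-methoxybenzyl chloride; 2 geranyl bromide
Product: 4 (E)-1-(4,8-dimethylnona-3,7-dien-1-yl)-3-methoxybenzene, via benzylic Grignard reagent 3 (not isolated)
Conditions: Mg, THF, 0 °C; then 2, Li2CuCl4 (3 mol %), THF, −20 → 0 °C
Reagents that add atoms: none
Why: Copper-catalysed Grignard cross-coupling with a primary allylic bromide should join the benzylic carbon (C7) to C6 at the alpha position in THF with the E alkene untouched; no stereocentre is formed.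

Step 2
Reactants: 4 (E)-1-(4,8-dimethylnona-3,7-dien-1-yl)-3-methoxybenzene
Product: 5 (5R,10R)-13-methoxypodocarpa-8,11,13-triene
Conditions: (S)-3,3'-dichloro-1,1'-bi-2-naphthol·SbCl5 (1:1), CH2Cl2, −78 °C
Reagents that add atoms: none
Why: The binaphthol, made strongly acidic by SbCl5, protonates the terminal alkene at C3 on one enantioface; the C4 cation is attacked by the E alkene, the C10 cation is captured by the arene, and the arene proton is lost. The closest known reaction type is the enantioselective proton-initiated polyene cyclisation of homogeranyl arenes with binaphthol–SnCl4 or binaphthol–SbCl5 acids. Ring A closes by 6-endo cation–alkene addition (C4–C5) and ring B by 6-endo Friedel–Crafts alkylation (C9–C10). C5 and C10 are set together: anti addition across the E alkene in a chair-chair fold fixes the trans relation of C5-H and the C10 methyl, and the protonation face chosen by the chiral acid fixes the absolute sense. The step needs arene attack para to the methoxy group and complete bicyclisation; the para site is more activated and less hindered than the ortho site between the methoxy group and the tether, and the electron-rich anisole terminator should outrun elimination to monocyclic alkenes.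

Step 3
Reactants: 5 (5R,10R)-13-methoxypodocarpa-8,11,13-triene
Product: 6 (5R,10R)-13-methoxypodocarpa-8,11,13-trien-7-one
Conditions: CrO3, AcOH/H2O, rt
Reagents that add atoms: CrO3, O=[Cr](=O)=O
Why: Benzylic oxidation with hexavalent chromium should be specific for C7, the only benzylic methylene (C10 is quaternary), as is usual for podocarpatrienes; no stereocentre is touched.

Step 4
Reactants: 6 (5R,10R)-13-methoxypodocarpa-8,11,13-trien-7-one
Product: 7 (5R,7R,10R)-13-methoxypodocarpa-8,11,13-trien-7-ol
Conditions: NaBH4, MeOH/THF, 0 °C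
Reagents that add atoms: none
Why: Borohydride reduction puts C7 at the alcohol level, which can pass the Birch step as an alkoxide; axial hydride delivery should favour the 7-OH syn to the C10 methyl, but either epimer serves because C7 is re-oxidised in step 7.

Step 5
Reactants: 7 (5R,7R,10R)-13-methoxypodocarpa-8,11,13-trien-7-ol
Product: 9 (5R,7R,10R)-7-hydroxypodocarp-8-en-13-one, via Birch dienol ether 8 (not isolated)
Conditions: Li, NH3(l)/THF, t-BuOH, −78 → −33 °C; isoprene, then NH4Cl; then (CO2H)2, MeOH/THF/H2O, rt
Reagents that add atoms: water, O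
Why: Birch reduction of the anisole ring should place the new hydrogens at C11 and C14, keeping the enol ether and the tetrasubstituted C8=C9 alkene, while the benzylic oxygen survives as its lithium alkoxide (excess metal is destroyed before any acid stronger than tert-butanol is added); oxalic acid then hydrolyses the enol ether to the beta,gamma-unsaturated ketone without conjugation, as in the estrogen methyl ether to 5(10)-en-3-one sequence.

Step 6
Reactants: 9 (5R,7R,10R)-7-hydroxypodocarp-8-en-13-one; 10 ethyl (triphenylphosphoranylidene)acetate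
Product: 11 ethyl [(5R,7R,10R)-7-hydroxypodocarp-8-en-13-ylidene]acetate (alkene isomers)
Conditions: 10, PhCO2H (cat.), toluene, 90 °C
Reagents that add atoms: none
Why: Wittig olefination with the stabilised, nearly neutral ylide is chosen over a phosphonate anion so that the beta,gamma-enone is not pulled into conjugation; alkene geometry is irrelevant because both isomers give the same C13 centre in step 9.

Step 7
Reactants: 11 ethyl [(5R,7R,10R)-7-hydroxypodocarp-8-en-13-ylidene]acetate
Product: 12 ethyl [(5R,10R)-7-oxopodocarp-8-en-13-ylidene]acetate (alkene isomers)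
Conditions: Dess–Martin periodinane, CH2Cl2, 0 °C → rt
Reagents that add atoms: none
Why: Dess–Martin oxidation of the secondary allylic alcohol should give the tetrasubstituted C7 enone under non-basic conditions that leave the doubly allylic C14 methylene alone.

Step 8
Reactants: 12 ethyl [(5R,10R)-7-oxopodocarp-8-en-13-ylidene]acetate
Product: 14 ethyl [(5R,10R,11S)-11-hydroxy-7-oxopodocarp-8-en-13-ylidene]acetate (11-OH anti), via silyl dienol ether 13 (not isolated)
Conditions: TMSOTf, Et3N, CH2Cl2, 0 °C; then mCPBA, NaHCO3, CH2Cl2, −20 °C; aq. citric acid work-up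
Reagents that add atoms: mCPBA, OOC(=O)c1cccc(Cl)c1
Why: Equilibrating silylation should give the through-conjugated 7-silyloxy-7,9(11)-diene, and the peracid attacks its gamma terminus C11 (vinylogous Rubottom oxidation, as in the 6-hydroxylation of steroidal 3,5-dienol ethers) from the face opposite the axial C10 methyl, which sets C11; C8 is fully substituted and the enoate alkene is electron-poor, so neither competes.

Step 9
Reactants: 14 ethyl [(5R,10R,11S)-11-hydroxy-7-oxopodocarp-8-en-13-ylidene]acetate
Product: 15 ethyl [(5R,10R,11S,13R)-11-hydroxy-7-oxopodocarp-8-en-13-yl]acetate (side chain syn; 11-OH anti)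
Conditions: [Rh(nbd)(dppb)]BF4 (5 mol %), H2 (50 bar), CH2Cl2, rt
Reagents that add atoms: none
Why: In this hydroxyl-directed homogeneous hydrogenation the cationic rhodium catalyst binds the homoallylic C11 hydroxyl and delivers hydrogen to C13 on the same face, so the side chain ends trans to the 11-OH (syn to the C10 methyl) from either alkene isomer; the tetrasubstituted enone alkene should be inert to this catalyst and high pressure suppresses alkene migration.

Step 10
Reactants: 15 ethyl [(5R,10R,11S,13R)-11-hydroxy-7-oxopodocarp-8-en-13-yl]acetate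
Product: 16 ethyl [11-(tert-butyldimethylsilyloxy)-7-oxopodocarp-8-en-13-yl]acetate (configurations as in 15)
Conditions: TBSOTf, 2,6-lutidine, CH2Cl2, −78 → 0 °C
Reagents that add atoms: TBSOTf, CC(C)(C)[Si](C)(C)OS(=O)(=O)C(F)(F)F
Why: Silylation with the silyl triflate and a hindered base is the standard way to protect a hindered secondary alcohol, and the TBS ether lasts until the final step.

Step 11
Reactants: 16 ethyl [11-(tert-butyldimethylsilyloxy)-7-oxopodocarp-8-en-13-yl]acetate
Product: 17 ethyl [11-(tert-butyldimethylsilyloxy)-7-hydroxypodocarp-8-en-13-yl]acetate (7-OH syn)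
Conditions: NaBH4, CeCl3·7H2O, MeOH, −40 °C
Reagents that add atoms: none
Why: Luche reduction should give clean 1,2-reduction of the tetrasubstituted enone without touching the ester, and axial hydride attack from the face opposite the C10 methyl should give the pseudoequatorial 7-OH syn to that methyl, as in the reduction of steroidal 7-keto-5-enes to the equatorial alcohols.

Step 12
Reactants: 17 ethyl [11-(tert-butyldimethylsilyloxy)-7-hydroxypodocarp-8-en-13-yl]acetate
Product: 18 ethyl [11-(tert-butyldimethylsilyloxy)-7-(triethylsilyloxy)podocarp-8-en-13-yl]acetate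
Conditions: TESCl, imidazole, DMF, 0 °C → rt
Reagents that add atoms: TESCl, CC[Si](Cl)(CC)CC
Why: Standard silylation; the TES ether is chosen because it can later be removed in the presence of the C11 TBS ether, which keeps the two oxygens distinguishable.

Step 13
Reactants: 18 ethyl [11-(tert-butyldimethylsilyloxy)-7-(triethylsilyloxy)podocarp-8-en-13-yl]acetate
Product: 19 [11-(tert-butyldimethylsilyloxy)-7-(triethylsilyloxy)podocarp-8-en-13-yl]acetaldehyde
Conditions: iBu2AlH (1.1 equiv), CH2Cl2, −78 °C; MeOH, then aq. potassium sodium tartrate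
Reagents that add atoms: none
Why: Partial reduction of the ethyl ester by the aluminium hydride at low temperature, where the aluminium hemiacetal persists until hydrolysis, should give the aldehyde (C15) directly.

Step 14
Reactants: 19 [11-(tert-butyldimethylsilyloxy)-7-(triethylsilyloxy)podocarp-8-en-13-yl]acetaldehyde
Product: 21 [11-(tert-butyldimethylsilyloxy)-8,9-dioxo-7-(triethylsilyloxy)-8,9-secopodocarpan-13-yl]acetaldehyde, via ozonide 20 (not isolated)
Conditions: O3, CH2Cl2, −78 °C; then PPh3, −78 °C → rt
Reagents that add atoms: ozone, [O-][O+]=O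
Why: Ozonolysis cleaves the only alkene, the electron-rich tetrasubstituted C8=C9 ring-fusion bond, and so turns rings B and C into the ten-membered 8,9-dione just as 9,10-octalin gives cyclodecane-1,6-dione; no stereocentre is at a reacting carbon and the neutral phosphine work-up avoids base-induced transannular aldol reactions.

Step 15
Reactants: 21 [11-(tert-butyldimethylsilyloxy)-8,9-dioxo-7-(triethylsilyloxy)-8,9-secopodocarpan-13-yl]acetaldehyde
Product: 22 11-(tert-butyldimethylsilyloxy)-8-hydroxy-7-(triethylsilyloxy)-8,9-seco-17-norkaurane-9,15-dione (ent series; C8 epimers)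
Conditions: 3-benzyl-5-(2-hydroxyethyl)-4-methylthiazolium chloride (20 mol %), Et3N, t-BuOH/THF, 40 °C
Reagents that add atoms: none
Why: In this carbene-catalysed intramolecular crossed benzoin reaction the Breslow intermediate of the aldehyde (C15) adds to the C8 ketone and closes the five-membered ring, in preference to six-membered closure onto the C9 ketone, which is flanked by the quaternary C10 and the silyloxy-bearing C11; the new C8 carbinol centre is uncontrolled and is removed in step 16.

Step 16
Reactants: 22 11-(tert-butyldimethylsilyloxy)-8-hydroxy-7-(triethylsilyloxy)-8,9-seco-17-norkaurane-9,15-dione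
Product: 23 11-(tert-butyldimethylsilyloxy)-7-(triethylsilyloxy)-8,9-seco-17-norkaur-8(14)-ene-9,15-dione (ent series)
Conditions: SOCl2, pyridine, CH2Cl2, −40 → 0 °C
Reagents that add atoms: none
Why: Dehydration of the tertiary alpha-ketol through its chlorosulfite (the classical 17-hydroxy-20-ketone to 16-en-20-one conversion) should proceed by anti elimination of a C14 hydrogen within the five-membered ring to give the conjugated cyclopentenone, the lone C7 hydrogen being shielded by its silyloxy group.

Step 17
Reactants: 23 11-(tert-butyldimethylsilyloxy)-7-(triethylsilyloxy)-8,9-seco-17-norkaur-8(14)-ene-9,15-dione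
Product: 27 11-(tert-butyldimethylsilyloxy)-7-(triethylsilyloxy)-8,9-secokaura-8(14),16-diene-9,15-dione (ent series), via lithium enolate 24 (not isolated), via Mannich base 25 (not isolated), via methiodide 26 (not isolated)
Conditions: LiN(iPr)2, THF, −78 °C; CH2=NMe2+ I−, −78 → 0 °C; then MeI, CH2Cl2, rt; then sat. aq. NaHCO3, rt
Reagents that add atoms: dimethylmethyleneammonium iodide (Eschenmoser's salt), C=[N+](C)C.[I-]
Why: Kinetic alpha'-deprotonation of the cyclopentenone at C16, Mannich reaction with Eschenmoser's salt, N-methylation and mild-base elimination is the standard alpha-methylenation of cyclopentanones; the C9 ketone should not compete because its only alpha hydrogen is the hindered tertiary C11-H, and low temperature and a weak final base avoid deprotonation at C13.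

Step 18
Reactants: 27 11-(tert-butyldimethylsilyloxy)-7-(triethylsilyloxy)-8,9-secokaura-8(14),16-diene-9,15-dione
Product: 28 11-(tert-butyldimethylsilyloxy)-7-hydroxy-8,9-secokaura-8(14),16-diene-9,15-dione (ent series)
Conditions: HF·pyridine, pyridine, THF, 0 °C
Reagents that add atoms: none
Why: Buffered HF·pyridine should cleave the secondary TES ether selectively in the presence of the more hindered TBS ether (a standard rate difference) without harming the cross-conjugated dienone.

Step 19
Reactants: 28 11-(tert-butyldimethylsilyloxy)-7-hydroxy-8,9-secokaura-8(14),16-diene-9,15-dione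
Product: 29 7-acetoxy-11-(tert-butyldimethylsilyloxy)-8,9-secokaura-8(14),16-diene-9,15-dione (ent series)
Conditions: Ac2O, pyridine, CH2Cl2, 0 °C → rt
Reagents that add atoms: acetic anhydride, CC(=O)OC(C)=O
Why: Acetylation of the free allylic C7 alcohol in pyridine, without a nucleophilic catalyst that could add to the enone or displace the new allylic acetate, retains the C7 configuration.

Step 20
Reactants: 29 7-acetoxy-11-(tert-butyldimethylsilyloxy)-8,9-secokaura-8(14),16-diene-9,15-dione
Product: 30 (5R,7R,10R,11S,13S)-7-acetoxy-11-hydroxy-8,9-secokaura-8(14),16-diene-9,15-dione (ent series; CNP0159088.1)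
Conditions: HF (48 % aq.), MeCN, 0 °C → rt
Reagents that add atoms: none
Why: Acidic fluoride desilylation removes the last silyl ether, and the acetate, the alpha-ketol and the methylene cyclopentenone should tolerate these conditions, which are routine for enone-bearing terpenoids.

**Compound list**

1 | 3-methoxybenzyl chloride | COc1cccc(CCl)c1 | starting material
2 | geranyl bromide, (2E)-1-bromo-3,7-dimethylocta-2,6-diene | CC(C)=CCC/C(C)=C/CBr | starting material
3 | (3-methoxybenzyl)magnesium chloride (in situ) | COc1cccc(C[Mg]Cl)c1 | intermediate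
4 | (E)-1-(4,8-dimethylnona-3,7-dien-1-yl)-3-methoxybenzene | COc1cccc(CC/C=C(\C)CCC=C(C)C)c1 | intermediate
5 | (5R,10R)-13-methoxypodocarpa-8,11,13-triene (ent series; C5-H anti to C10 methyl) | COc1ccc2c(c1)CC[C@@H]1C(C)(C)CCC[C@@]21C | intermediate
6 | (5R,10R)-13-methoxypodocarpa-8,11,13-trien-7-one | COc1ccc2c(c1)C(=O)C[C@@H]1C(C)(C)CCC[C@@]21C | intermediate
7 | (5R,7R,10R)-13-methoxypodocarpa-8,11,13-trien-7-ol (expected major epimer, 7-OH syn) | COc1ccc2c(c1)[C@H](O)C[C@@H]1C(C)(C)CCC[C@@]21C | intermediate
8 | (5R,7R,10R)-13-methoxypodocarpa-8,12-dien-7-ol (in situ) | COC1=CCC2=C(C1)[C@H](O)C[C@@H]1C(C)(C)CCC[C@@]21C | intermediate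
9 | (5R,7R,10R)-7-hydroxypodocarp-8-en-13-one | O=C1CCC2=C(C1)[C@H](O)C[C@@H]1C(C)(C)CCC[C@@]21C | intermediate
10 | ethyl (triphenylphosphoranylidene)acetate | CCOC(=O)C=P(c1ccccc1)(c1ccccc1)c1ccccc1 | starting material
11 | ethyl [(5R,7R,10R)-7-hydroxypodocarp-8-en-13-ylidene]acetate (alkene isomers) | CCOC(=O)C=C1CCC2=C(C1)[C@H](O)C[C@@H]1C(C)(C)CCC[C@@]21C | intermediate
12 | ethyl [(5R,10R)-7-oxopodocarp-8-en-13-ylidene]acetate (alkene isomers) | CCOC(=O)C=C1CCC2=C(C1)C(=O)C[C@@H]1C(C)(C)CCC[C@@]21C | intermediate
13 | ethyl [(5R,10R)-7-(trimethylsilyloxy)podocarpa-7,9(11)-dien-13-ylidene]acetate (in situ) | CCOC(=O)C=C1CC=C2C(C1)=C(O[Si](C)(C)C)C[C@@H]1C(C)(C)CCC[C@@]21C | intermediate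
14 | ethyl [(5R,10R,11S)-11-hydroxy-7-oxopodocarp-8-en-13-ylidene]acetate (11-OH anti; alkene isomers) | CCOC(=O)C=C1C[C@H](O)C2=C(C1)C(=O)C[C@@H]1C(C)(C)CCC[C@@]21C | intermediate
15 | ethyl [(5R,10R,11S,13R)-11-hydroxy-7-oxopodocarp-8-en-13-yl]acetate (11-OH anti; side chain syn) | CCOC(=O)C[C@H]1C[C@H](O)C2=C(C1)C(=O)C[C@@H]1C(C)(C)CCC[C@@]21C | intermediate
16 | ethyl [11-(tert-butyldimethylsilyloxy)-7-oxopodocarp-8-en-13-yl]acetate (configurations as in 15) | CCOC(=O)C[C@H]1C[C@H](O[Si](C)(C)C(C)(C)C)C2=C(C1)C(=O)C[C@@H]1C(C)(C)CCC[C@@]21C | intermediate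
17 | ethyl [11-(tert-butyldimethylsilyloxy)-7-hydroxypodocarp-8-en-13-yl]acetate (7-OH syn) | CCOC(=O)C[C@H]1C[C@H](O[Si](C)(C)C(C)(C)C)C2=C(C1)[C@H](O)C[C@@H]1C(C)(C)CCC[C@@]21C | intermediate
18 | ethyl [11-(tert-butyldimethylsilyloxy)-7-(triethylsilyloxy)podocarp-8-en-13-yl]acetate | CCOC(=O)C[C@H]1C[C@H](O[Si](C)(C)C(C)(C)C)C2=C(C1)[C@H](O[Si](CC)(CC)CC)C[C@@H]1C(C)(C)CCC[C@@]21C | intermediate
19 | [11-(tert-butyldimethylsilyloxy)-7-(triethylsilyloxy)podocarp-8-en-13-yl]acetaldehyde | O=CC[C@H]1C[C@H](O[Si](C)(C)C(C)(C)C)C2=C(C1)[C@H](O[Si](CC)(CC)CC)C[C@@H]1C(C)(C)CCC[C@@]21C | intermediate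
20 | 8,9-ozonide (8,9-epoxy-8,9-epidioxy compound) of 19 (in situ; C8 and C9 undefined) | O=CC[C@H]1C[C@H](O[Si](C)(C)C(C)(C)C)C23OOC(C1)(O2)[C@H](O[Si](CC)(CC)CC)C[C@@H]1C(C)(C)CCC[C@@]31C | intermediate
21 | [11-(tert-butyldimethylsilyloxy)-8,9-dioxo-7-(triethylsilyloxy)-8,9-secopodocarpan-13-yl]acetaldehyde (ten-membered diketone; C5, C7, C10, C11, C13 as in the target) | O=CC[C@H]1C[C@H](O[Si](C)(C)C(C)(C)C)C(=O)[C@]2(C)CCCC(C)(C)[C@H]2C[C@@H](O[Si](CC)(CC)CC)C(=O)C1 | intermediate
22 | 11-(tert-butyldimethylsilyloxy)-8-hydroxy-7-(triethylsilyloxy)-8,9-seco-17-norkaurane-9,15-dione (ent series; C8 undefined) | O=C1C[C@H]2C[C@H](O[Si](C)(C)C(C)(C)C)C(=O)[C@]3(C)CCCC(C)(C)[C@H]3C[C@@H](O[Si](CC)(CC)CC)C1(O)C2 | intermediate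
23 | 11-(tert-butyldimethylsilyloxy)-7-(triethylsilyloxy)-8,9-seco-17-norkaur-8(14)-ene-9,15-dione (ent series) | O=C1C[C@H]2C[C@H](O[Si](C)(C)C(C)(C)C)C(=O)[C@]3(C)CCCC(C)(C)[C@H]3C[C@@H](O[Si](CC)(CC)CC)C1=C2 | intermediate
24 | lithium 15,16-enolate of 23 (in situ) | [Li]OC1=C[C@H]2C[C@H](O[Si](C)(C)C(C)(C)C)C(=O)[C@]3(C)CCCC(C)(C)[C@H]3C[C@@H](O[Si](CC)(CC)CC)C1=C2 | intermediate
25 | 16-(dimethylaminomethyl) derivative of 23 (in situ; C16 undefined) | CN(C)CC1C(=O)C2=C[C@@H]1C[C@H](O[Si](C)(C)C(C)(C)C)C(=O)[C@]1(C)CCCC(C)(C)[C@H]1C[C@H]2O[Si](CC)(CC)CC | intermediate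
26 | 16-(trimethylammoniomethyl) iodide of 23 (in situ; C16 undefined) | C[N+](C)(C)CC1C(=O)C2=C[C@@H]1C[C@H](O[Si](C)(C)C(C)(C)C)C(=O)[C@]1(C)CCCC(C)(C)[C@H]1C[C@H]2O[Si](CC)(CC)CC.[I-] | intermediate
27 | 11-(tert-butyldimethylsilyloxy)-7-(triethylsilyloxy)-8,9-secokaura-8(14),16-diene-9,15-dione (ent series) | C=C1C(=O)C2=C[C@@H]1C[C@H](O[Si](C)(C)C(C)(C)C)C(=O)[C@]1(C)CCCC(C)(C)[C@H]1C[C@H]2O[Si](CC)(CC)CC | intermediate
28 | 11-(tert-butyldimethylsilyloxy)-7-hydroxy-8,9-secokaura-8(14),16-diene-9,15-dione (ent series) | C=C1C(=O)C2=C[C@@H]1C[C@H](O[Si](C)(C)C(C)(C)C)C(=O)[C@]1(C)CCCC(C)(C)[C@H]1C[C@H]2O | intermediate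
29 | 7-acetoxy-11-(tert-butyldimethylsilyloxy)-8,9-secokaura-8(14),16-diene-9,15-dione (ent series) | C=C1C(=O)C2=C[C@@H]1C[C@H](O[Si](C)(C)C(C)(C)C)C(=O)[C@]1(C)CCCC(C)(C)[C@H]1C[C@H]2OC(C)=O | intermediate
30 | (5R,7R,10R,11S,13S)-7-acetoxy-11-hydroxy-8,9-secokaura-8(14),16-diene-9,15-dione (ent series; CNP0159088.1) | C=C1C(=O)C2=C[C@@H]1C[C@H](O)C(=O)[C@]1(C)CCCC(C)(C)[C@H]1C[C@H]2OC(C)=O | target

**Step count and risks**

Total step count: 20. Longest linear sequence: 20 steps (from 1 or 2 to 30); the ylide 10 enters at step 6.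

The three steps most likely to fail:

Step 5. The benzylic C7–O bond may be lost by hydrogenolysis before the arene is reduced, or the ring may be over-reduced. The fallback sets out from 5 and returns at 9; it inverts the order of oxidation and dearomatisation. Birch reduction of 5 itself (Li, NH3, t-BuOH) should give (5R,10R)-13-methoxypodocarpa-8,12-diene F1. Acid-catalysed exchange with ethylene glycol should convert the enol ether into (5R,10R)-13,13-ethylenedioxypodocarp-8-ene F2 without moving the C8=C9 alkene. Allylic oxidation with CrO3·3,5-dimethylpyrazole is expected at C7, since C11 is crowded by C1 and the C10 methyl and C14 adjoins the ketal, to give (5R,10R)-13,13-ethylenedioxypodocarp-8-en-7-one F3. Luche reduction should give (5R,7R,10R)-13,13-ethylenedioxypodocarp-8-en-7-ol F4, and mild aqueous acid unmasks the ketone to rejoin the route at 9.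

Step 9. Water may be lost from the gamma-hydroxy enone 14 with aromatisation of ring C, the exocyclic alkene may migrate into the ring before hydrogen is delivered, or the facial direction may be too weak. The fallback sets out from 12 and returns at 15; it replaces substrate direction by reagent control and moves the hydroxylation behind the reduction. The alkene isomers of 12 are separated into ethyl (E)-[(5R,10R)-7-oxopodocarp-8-en-13-ylidene]acetate F5 and ethyl (Z)-[(5R,10R)-7-oxopodocarp-8-en-13-ylidene]acetate F6. Each is hydrogenated with the matched antipode of a chiral iridium phosphine–oxazoline catalyst, [Ir(cod)((S)- or (R)-tBu-PHOX)][B(3,5-(CF3)2C6H3)4], since E and Z isomers give opposite C13 configurations with one antipode; both should converge on ethyl [(5R,10R)-7-oxopodocarp-8-en-13-yl]acetate (side chain syn) F7. Silylation (TMSOTf, Et3N) then gives ethyl [(5R,10R)-7-(trimethylsilyloxy)podocarpa-7,9(11)-dien-13-yl]acetate F8, whose oxidation with mCPBA anti to the C10 methyl returns to 15 without ever passing through the fragile hydroxy alkylidene 14.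

Step 15. Transannular aldol reactions of the cyclodecanedione, epimerisation at C7 next to the C8 ketone under the basic carbene conditions, or six-membered closure onto C9 may compete. The fallback sets out from 21 and returns at 22; it uses reductive instead of umpolung coupling. Ketyl (pinacol) cyclisation with SmI2 (THF, t-BuOH, −78 °C), in which the aldehyde is reduced first and adds to the C8 ketone, should give 11-(tert-butyldimethylsilyloxy)-8,15-dihydroxy-7-(triethylsilyloxy)-8,9-seco-17-norkauran-9-one F9. Oxidation of its secondary C15 alcohol with Dess–Martin periodinane, which leaves the tertiary C8 alcohol, returns to 22.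

Further compounds
F1 | step 5 | (5R,10R)-13-methoxypodocarpa-8,12-diene | COC1=CCC2=C(C1)CC[C@@H]1C(C)(C)CCC[C@@]21C
F2 | step 5 | (5R,10R)-13,13-ethylenedioxypodocarp-8-ene | O1CCOC12CCC3=C(C2)CC[C@@H]2C(C)(C)CCC[C@@]32C
F3 | step 5 | (5R,10R)-13,13-ethylenedioxypodocarp-8-en-7-one | O1CCOC12CCC3=C(C2)C(=O)C[C@@H]2C(C)(C)CCC[C@@]32C
F4 | step 5 | (5R,7R,10R)-13,13-ethylenedioxypodocarp-8-en-7-ol | O1CCOC12CCC3=C(C2)[C@H](O)C[C@@H]2C(C)(C)CCC[C@@]32C
F5 | step 9 | ethyl (E)-[(5R,10R)-7-oxopodocarp-8-en-13-ylidene]acetate | CCOC(=O)/C=C1\CCC2=C(C1)C(=O)C[C@@H]1C(C)(C)CCC[C@@]21C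
F6 | step 9 | ethyl (Z)-[(5R,10R)-7-oxopodocarp-8-en-13-ylidene]acetate | CCOC(=O)/C=C1/CCC2=C(C1)C(=O)C[C@@H]1C(C)(C)CCC[C@@]21C
F7 | step 9 | ethyl [(5R,10R)-7-oxopodocarp-8-en-13-yl]acetate (side chain syn to the C10 methyl) | CCOC(=O)C[C@H]1CCC2=C(C1)C(=O)C[C@@H]1C(C)(C)CCC[C@@]21C
F8 | step 9 | ethyl [(5R,10R)-7-(trimethylsilyloxy)podocarpa-7,9(11)-dien-13-yl]acetate | CCOC(=O)C[C@H]1CC=C2C(C1)=C(O[Si](C)(C)C)C[C@@H]1C(C)(C)CCC[C@@]21C
F9 | step 15 | 11-(tert-butyldimethylsilyloxy)-8,15-dihydroxy-7-(triethylsilyloxy)-8,9-seco-17-norkauran-9-one (C8 and C15 undefined) | OC1C[C@H]2C[C@H](O[Si](C)(C)C(C)(C)C)C(=O)[C@]3(C)CCCC(C)(C)[C@H]3C[C@@H](O[Si](CC)(CC)CC)C1(O)C2
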